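Ring C is disconnected at C3–C4 and C2=C3, so that C3 with its methoxy group arrives as a one-carbon ylide. The feature exploited is that C3 lies alone between the C4 carbonyl and C2, while ring A carries oxygen on both carbons flanking C4a (C5 and C8a). In one operation methoxymethylenetriphenylphosphorane is C-acylated by a benzoyl chloride and the resulting keto ylide olefinates a neighbouring aryl ester, closing the pyranone. The precursor is a mirror-symmetric 2,6-bis(aroyloxy)-3,4,5-trimethoxybenzoyl chloride whose two identical ring B esters make the choice of ester immaterial; the unused one becomes a protected 5-hydroxyl.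

Key step: step 10

Remark: compounds 1, 9 and 16 and all reagents (including the Vilsmeier salt of step 4) are taken as purchasable. The substitution pattern of 15 maps onto C4a, C8a/C5 and C8–C6 of the target without change. The carboxyl carbon of 15 is brought in as an aldehyde and oxidised after the aroylation, so that no free hydroxy acid has to be acylated.

Step 1
Reactants: 1 2,3,4-trimethoxybenzaldehyde
Product: 2 5-bromo-2,3,4-trimethoxybenzaldehyde
Conditions: NBS, DMF, rt
Reagents that add atoms: N-bromosuccinimide, O=C1CCC(=O)N1Br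
Why: Electrophilic aromatic bromination should go to C5 because this position is ortho to the 4-methoxy group, para to the 2-methoxy group and meta to the formyl group, so every substituent directs there.

Step 2
Reactants: 2 5-bromo-2,3,4-trimethoxybenzaldehyde
Product: 4 5-bromo-2,3,4-trimethoxyphenol, via aryl formate 3 (not isolated)
Conditions: mCPBA, CH2Cl2, rt; then K2CO3, MeOH, rt
Reagents that add atoms: 3-chloroperoxybenzoic acid (mCPBA), OOC(=O)c1cccc(Cl)c1
Why: Baeyer–Villiger oxidation of the Dakin type, in which the aryl group, enriched by the ortho and para methoxy groups, migrates in preference to hydride to give formate 3, which mild methanolysis converts into the phenol while the aryl bromide is untouched.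

Step 3
Reactants: 4 5-bromo-2,3,4-trimethoxyphenol
Product: 6 4,5,6-trimethoxybenzene-1,3-diol, via pinacol boronate 5 (not isolated)
Conditions: B2pin2, PdCl2(dppf) (cat.), KOAc, dioxane, 90 °C; then 30% aq. H2O2, aq. NaOH, THF, 0 °C
Reagents that add atoms: hydrogen peroxide, OO; bis(pinacolato)diboron, CC1(C)OB(OC1(C)C)B1OC(C)(C)C(C)(C)O1 (boron of 5 only)
Why: Miyaura borylation with the weak base KOAc tolerates the free phenol and turns the C–Br bond into a C–B bond, and alkaline peroxide then converts C–B into C–OH at the same carbon by boron-to-oxygen aryl migration, which should deliver the symmetric resorcinol.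

Step 4
Reactants: 6 4,5,6-trimethoxybenzene-1,3-diol
Product: 8 2,6-dihydroxy-3,4,5-trimethoxybenzaldehyde, via iminium chloride 7 (not isolated)
Conditions: (chloromethylene)dimethyliminium chloride, MeCN, 0 °C → rt; then H2O, 50 °C
Reagents that add atoms: (chloromethylene)dimethyliminium chloride, C[N+](C)=CCl.[Cl-]; water, O
Why: Vilsmeier–Haack formylation of a free resorcinol, in which the only unsubstituted ring carbon, C2, is ortho to both hydroxyls and para to the 5-methoxy group, so substitution can only occur there, and hydrolysis of iminium salt 7 frees the aldehyde.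

Step 5
Reactants: 9 methyl 3,5-dihydroxy-4-methoxybenzoate
Product: 10 methyl 3,5-bis(benzyloxy)-4-methoxybenzoate
Conditions: BnBr, K2CO3, DMF, 60 °C
Reagents that add atoms: benzyl bromide, BrCc1ccccc1
Why: Williamson ether synthesis on the two equivalent phenols, under carbonate conditions that do not touch the methyl ester.

Step 6
Reactants: 10 methyl 3,5-bis(benzyloxy)-4-methoxybenzoate
Product: 11 3,5-bis(benzyloxy)-4-methoxybenzoic acid
Conditions: LiOH, THF/MeOH/H2O, 50 °C; then aq. HCl
Reagents that add atoms: lithium hydroxide, [Li+].[OH-]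
Why: Saponification of the methyl ester, to which the benzyl and methyl aryl ethers are inert.

Step 7
Reactants: 11 3,5-bis(benzyloxy)-4-methoxybenzoic acid (2.3 equiv); 8 2,6-dihydroxy-3,4,5-trimethoxybenzaldehyde
Product: 13 2-formyl-4,5,6-trimethoxy-1,3-phenylene bis[3,5-bis(benzyloxy)-4-methoxybenzoate], via acid chloride 12 (not isolated)
Conditions: 11, (COCl)2, DMF (cat.), CH2Cl2, rt, evaporate; then 8, Et3N, DMAP (cat.), CH2Cl2, 0 °C → rt
Reagents that add atoms: oxalyl chloride, O=C(Cl)C(Cl)=O (chlorine of 12 only)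
Why: Acid chloride formation followed by DMAP-catalysed O-acylation of both phenols of 8, whose aldehyde has no enolisable position, the excess of 12 driving the second, hydrogen-bonded hydroxyl to react.

Step 8
Reactants: 13 2-formyl-4,5,6-trimethoxy-1,3-phenylene bis[3,5-bis(benzyloxy)-4-methoxybenzoate]
Product: 14 2,6-bis{[3,5-bis(benzyloxy)-4-methoxybenzoyl]oxy}-3,4,5-trimethoxybenzoic acid
Conditions: NaClO2, NaH2PO4, 2-methyl-2-butene, THF/t-BuOH/H2O, 0 °C → rt
Reagents that add atoms: sodium chlorite, [Na+].[O-]Cl=O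
Why: Pinnick oxidation converts the hindered aryl aldehyde into the acid at about pH 4, where aryl esters and benzyl ethers are stable, and 2-methyl-2-butene traps the hypochlorous acid that could otherwise chlorinate the ring B arenes.

Step 9
Reactants: 14 2,6-bis{[3,5-bis(benzyloxy)-4-methoxybenzoyl]oxy}-3,4,5-trimethoxybenzoic acid
Product: 15 2,6-bis{[3,5-bis(benzyloxy)-4-methoxybenzoyl]oxy}-3,4,5-trimethoxybenzoyl chloride
Conditions: (COCl)2, DMF (cat.), CH2Cl2, 0 °C → rt
Reagents that add atoms: oxalyl chloride, O=C(Cl)C(Cl)=O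
Why: DMF-catalysed chlorination of the carboxylic acid works for 2,6-disubstituted benzoic acids and leaves aryl esters and benzyl ethers intact, as in the preparation of O-acylsalicyloyl chlorides.

Step 10
Reactants: 15 2,6-bis{[3,5-bis(benzyloxy)-4-methoxybenzoyl]oxy}-3,4,5-trimethoxybenzoyl chloride; 16 (methoxymethyl)triphenylphosphonium chloride (2.1 equiv)
Product: 20 2-[3,5-bis(benzyloxy)-4-methoxyphenyl]-3,6,7,8-tetramethoxy-4-oxo-4H-chromen-5-yl 3,5-bis(benzyloxy)-4-methoxybenzoate, via ylide 17 (not isolated), via acylphosphonium chloride 18 (not isolated), via keto ylide 19 (not isolated)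
Conditions: 16, NaN(SiMe3)2 (2.05 equiv), THF, 0 °C; then 15 added slowly, −78 °C → rt; then toluene, 100 °C
Reagents that add atoms: none
Why: Ylide 17 is C-acylated by the acyl chloride of 15 at −78 °C to give phosphonium salt 18 (C3–C4 bond), which the second equivalent of 17 deprotonates to the α-methoxy β-keto ylide 19. On heating, the ylide carbon of 19 adds to the carbonyl of an ortho aroyloxy group and the oxaphosphetane collapses with loss of triphenylphosphine oxide, forming C2=C3 (intramolecular ester Wittig reaction). The closest known reaction type is the chromone synthesis from O-acylsalicylic acid derivatives and phosphoranes by ylide acylation followed by intramolecular ester olefination; here the ylide carries a methoxy group. Ring C closes in a 6-exo-trig mode, the attacked ester C=O lying outside the forming six-membered ring. No stereocentre is created. The step needs attack at the acyl chloride before the aryl esters, which the far higher electrophilicity of the chloride at low temperature and the electron-rich trialkoxybenzoyl esters should secure, while the mirror symmetry of 15 makes the two esters equivalent, so that the one left over simply becomes the 5-O-aroyl group.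

Step 11
Reactants: 20 2-[3,5-bis(benzyloxy)-4-methoxyphenyl]-3,6,7,8-tetramethoxy-4-oxo-4H-chromen-5-yl 3,5-bis(benzyloxy)-4-methoxybenzoate
Product: 21 2-[3,5-bis(benzyloxy)-4-methoxyphenyl]-5-hydroxy-3,6,7,8-tetramethoxy-4H-chromen-4-one
Conditions: K2CO3, MeOH/THF, rt; then dilute aq. HCl
Reagents that add atoms: none
Why: Base-mediated transesterification (methanolysis) of the activated aryl ester at C5, the only ester in 20, should free the chelated 5-hydroxyl and return the ring B acyl group as methyl ester 10, which can be fed back into step 6.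

Step 12
Reactants: 21 2-[3,5-bis(benzyloxy)-4-methoxyphenyl]-5-hydroxy-3,6,7,8-tetramethoxy-4H-chromen-4-one
Product: 22 5,3',5'-trihydroxy-3,6,7,8,4'-pentamethoxyflavone
Conditions: H2 (1 atm), 10% Pd/C, EtOAc/MeOH, rt
Reagents that add atoms: none
Why: Catalytic hydrogenolysis of the two benzyl aryl ethers under mild conditions, under which the tetrasubstituted, cross-conjugated C2=C3 bond of the flavone and the methyl ethers should not react.

Compound list
1 | 2,3,4-trimethoxybenzaldehyde | COc1ccc(C=O)c(OC)c1OC | starting material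
2 | 5-bromo-2,3,4-trimethoxybenzaldehyde | COc1c(Br)cc(C=O)c(OC)c1OC | intermediate
3 | 5-bromo-2,3,4-trimethoxyphenyl formate | COc1c(Br)cc(OC=O)c(OC)c1OC | intermediate
4 | 5-bromo-2,3,4-trimethoxyphenol | COc1c(Br)cc(O)c(OC)c1OC | intermediate
5 | 2,3,4-trimethoxy-5-(4,4,5,5-tetramethyl-1,3,2-dioxaborolan-2-yl)phenol | COc1c(B2OC(C)(C)C(C)(C)O2)cc(O)c(OC)c1OC | intermediate
6 | 4,5,6-trimethoxybenzene-1,3-diol | COc1c(O)cc(O)c(OC)c1OC | intermediate
7 | N-(2,6-dihydroxy-3,4,5-trimethoxybenzylidene)-N-methylmethanaminium chloride | C[N+](C)=Cc1c(O)c(OC)c(OC)c(OC)c1O.[Cl-] | intermediate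
8 | 2,6-dihydroxy-3,4,5-trimethoxybenzaldehyde | O=Cc1c(O)c(OC)c(OC)c(OC)c1O | intermediate
9 | methyl 3,5-dihydroxy-4-methoxybenzoate | COC(=O)c1cc(O)c(OC)c(O)c1 | starting material
10 | methyl 3,5-bis(benzyloxy)-4-methoxybenzoate | COC(=O)c1cc(OCc2ccccc2)c(OC)c(OCc2ccccc2)c1 | intermediate
11 | 3,5-bis(benzyloxy)-4-methoxybenzoic acid | OC(=O)c1cc(OCc2ccccc2)c(OC)c(OCc2ccccc2)c1 | intermediate
12 | 3,5-bis(benzyloxy)-4-methoxybenzoyl chloride | ClC(=O)c1cc(OCc2ccccc2)c(OC)c(OCc2ccccc2)c1 | intermediate
13 | 2-formyl-4,5,6-trimethoxy-1,3-phenylene bis[3,5-bis(benzyloxy)-4-methoxybenzoate] | O=Cc1c(OC(=O)c2cc(OCc3ccccc3)c(OC)c(OCc3ccccc3)c2)c(OC)c(OC)c(OC)c1OC(=O)c1cc(OCc2ccccc2)c(OC)c(OCc2ccccc2)c1 | intermediate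
14 | 2,6-bis{[3,5-bis(benzyloxy)-4-methoxybenzoyl]oxy}-3,4,5-trimethoxybenzoic acid | OC(=O)c1c(OC(=O)c2cc(OCc3ccccc3)c(OC)c(OCc3ccccc3)c2)c(OC)c(OC)c(OC)c1OC(=O)c1cc(OCc2ccccc2)c(OC)c(OCc2ccccc2)c1 | intermediate
15 | 2,6-bis{[3,5-bis(benzyloxy)-4-methoxybenzoyl]oxy}-3,4,5-trimethoxybenzoyl chloride | COc1c(OC)c(OC(=O)c2cc(OCc3ccccc3)c(OC)c(OCc3ccccc3)c2)c(C(Cl)=O)c(OC(=O)c2cc(OCc3ccccc3)c(OC)c(OCc3ccccc3)c2)c1OC | intermediate
16 | (methoxymethyl)triphenylphosphonium chloride | COC[P+](c1ccccc1)(c1ccccc1)c1ccccc1.[Cl-] | starting material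
17 | (methoxymethylene)triphenylphosphorane | COC=P(c1ccccc1)(c1ccccc1)c1ccccc1 | intermediate
18 | {2-[2,6-bis{[3,5-bis(benzyloxy)-4-methoxybenzoyl]oxy}-3,4,5-trimethoxyphenyl]-1-methoxy-2-oxoethyl}triphenylphosphonium chloride | COC(C(=O)c1c(OC(=O)c2cc(OCc3ccccc3)c(OC)c(OCc3ccccc3)c2)c(OC)c(OC)c(OC)c1OC(=O)c1cc(OCc2ccccc2)c(OC)c(OCc2ccccc2)c1)[P+](c1ccccc1)(c1ccccc1)c1ccccc1.[Cl-] | intermediate
19 | 2-[methoxy(triphenylphosphoranylidene)acetyl]-4,5,6-trimethoxy-1,3-phenylene bis[3,5-bis(benzyloxy)-4-methoxybenzoate] | COC(C(=O)c1c(OC(=O)c2cc(OCc3ccccc3)c(OC)c(OCc3ccccc3)c2)c(OC)c(OC)c(OC)c1OC(=O)c1cc(OCc2ccccc2)c(OC)c(OCc2ccccc2)c1)=P(c1ccccc1)(c1ccccc1)c1ccccc1 | intermediate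
20 | 2-[3,5-bis(benzyloxy)-4-methoxyphenyl]-3,6,7,8-tetramethoxy-4-oxo-4H-chromen-5-yl 3,5-bis(benzyloxy)-4-methoxybenzoate | COc1c(OCc2ccccc2)cc(cc1OCc1ccccc1)-c1oc2c(OC)c(OC)c(OC)c(OC(=O)c3cc(OCc4ccccc4)c(OC)c(OCc4ccccc4)c3)c2c(=O)c1OC | intermediate
21 | 2-[3,5-bis(benzyloxy)-4-methoxyphenyl]-5-hydroxy-3,6,7,8-tetramethoxy-4H-chromen-4-one | COc1c(OCc2ccccc2)cc(cc1OCc1ccccc1)-c1oc2c(OC)c(OC)c(OC)c(O)c2c(=O)c1OC | intermediate
22 | 5,3',5'-trihydroxy-3,6,7,8,4'-pentamethoxyflavone | COc1c(O)cc(-c2oc3c(OC)c(OC)c(OC)c(O)c3c(=O)c2OC)cc1O | target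

Total step count: 12. Longest linear sequence: 10 steps (steps 1–4 and 7–12 from 1); the ring B branch (steps 5 and 6) joins at step 7.

Steps most likely to fail

Step 10. The reactive ylide may add to an aryl ester carbonyl instead of the doubly ortho-substituted acyl chloride. The crowded α-methoxy keto ylide may also fail to olefinate the ester and merely shuttle the aroyl group between oxygen atoms, so that ring C does not close. The fallback is the classical diketone route. It sets out from resorcinol 6 and returns at 20. Houben–Hoesch acylation of 6 with methoxyacetonitrile (ZnCl2, HCl, Et2O, 0 °C) should give 1-(2,6-dihydroxy-3,4,5-trimethoxyphenyl)-2-methoxyethan-1-iminium chloride F1, which hot water hydrolyses to 1-(2,6-dihydroxy-3,4,5-trimethoxyphenyl)-2-methoxyethan-1-one F2. Double O-aroylation with acid chloride 12 (Et3N, DMAP, CH2Cl2) should give 2-(methoxyacetyl)-4,5,6-trimethoxy-1,3-phenylene bis[3,5-bis(benzyloxy)-4-methoxybenzoate] F3. Baker–Venkataraman rearrangement (LiN(SiMe3)2, THF, −20 °C → rt) should move one aroyl group to carbon and give 2-{3-[3,5-bis(benzyloxy)-4-methoxyphenyl]-2-methoxy-3-oxopropanoyl}-3-hydroxy-4,5,6-trimethoxyphenyl 3,5-bis(benzyloxy)-4-methoxybenzoate F4. Acid-catalysed cyclodehydration (TsOH, toluene, 80 °C) should then give 20, and the route continues with step 11.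

Step 3. Oxidative addition into the very electron-rich bromophenol may be slow, protodebromination may compete, and the resorcinol may degrade oxidatively under alkaline peroxide. The fallback protects the phenol and uses organolithium chemistry. It sets out from 4 and returns at 6. Benzylation of 4 (BnBr, K2CO3, DMF) should give 1-(benzyloxy)-5-bromo-2,3,4-trimethoxybenzene F5. Bromine–lithium exchange (n-BuLi, THF, −78 °C) should give [5-(benzyloxy)-2,3,4-trimethoxyphenyl]lithium F6. Trapping with 2-isopropoxy-4,4,5,5-tetramethyl-1,3,2-dioxaborolane should give 2-[5-(benzyloxy)-2,3,4-trimethoxyphenyl]-4,4,5,5-tetramethyl-1,3,2-dioxaborolane F7. Oxidation (H2O2, aq. NaOH, THF, 0 °C) should give 5-(benzyloxy)-2,3,4-trimethoxyphenol F8, and hydrogenolysis (H2, 10% Pd/C, EtOAc) should give 6.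

Step 4. Reaction of the Vilsmeier salt may stop at the phenolic oxygens, or the electron-rich resorcinol may decompose before substitution at the crowded C2 takes place. The fallback introduces the carbon at the acid oxidation level. It sets out from 6 and returns at 14, replacing steps 4, 7 and 8. Kolbe–Schmitt carboxylation of 6 (KHCO3, CO2, glycerol, 120 °C) can only occur at C2 and should give 2,6-dihydroxy-3,4,5-trimethoxybenzoic acid F9. Double O-aroylation with acid chloride 12 (pyridine, DMAP, rt, then aqueous pyridine before isolation to free the carboxyl group) should give acid 14.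

Further compounds
F1 | step 10 | 1-(2,6-dihydroxy-3,4,5-trimethoxyphenyl)-2-methoxyethan-1-iminium chloride | COCC(=[NH2+])c1c(O)c(OC)c(OC)c(OC)c1O.[Cl-]
F2 | step 10 | 1-(2,6-dihydroxy-3,4,5-trimethoxyphenyl)-2-methoxyethan-1-one | COCC(=O)c1c(O)c(OC)c(OC)c(OC)c1O
F3 | step 10 | 2-(methoxyacetyl)-4,5,6-trimethoxy-1,3-phenylene bis[3,5-bis(benzyloxy)-4-methoxybenzoate] | COCC(=O)c1c(OC(=O)c2cc(OCc3ccccc3)c(OC)c(OCc3ccccc3)c2)c(OC)c(OC)c(OC)c1OC(=O)c1cc(OCc2ccccc2)c(OC)c(OCc2ccccc2)c1
F4 | step 10 | 2-{3-[3,5-bis(benzyloxy)-4-methoxyphenyl]-2-methoxy-3-oxopropanoyl}-3-hydroxy-4,5,6-trimethoxyphenyl 3,5-bis(benzyloxy)-4-methoxybenzoate | COC(C(=O)c1cc(OCc2ccccc2)c(OC)c(OCc2ccccc2)c1)C(=O)c1c(O)c(OC)c(OC)c(OC)c1OC(=O)c1cc(OCc2ccccc2)c(OC)c(OCc2ccccc2)c1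
F5 | step 3 | 1-(benzyloxy)-5-bromo-2,3,4-trimethoxybenzene | COc1c(Br)cc(OCc2ccccc2)c(OC)c1OC
F6 | step 3 | [5-(benzyloxy)-2,3,4-trimethoxyphenyl]lithium | [Li]c1cc(OCc2ccccc2)c(OC)c(OC)c1OC
F7 | step 3 | 2-[5-(benzyloxy)-2,3,4-trimethoxyphenyl]-4,4,5,5-tetramethyl-1,3,2-dioxaborolane | COc1c(B2OC(C)(C)C(C)(C)O2)cc(OCc2ccccc2)c(OC)c1OC
F8 | step 3 | 5-(benzyloxy)-2,3,4-trimethoxyphenol | COc1c(O)cc(OCc2ccccc2)c(OC)c1OC
F9 | step 4 | 2,6-dihydroxy-3,4,5-trimethoxybenzoic acid | OC(=O)c1c(O)c(OC)c(OC)c(OC)c1O
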